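## Retrosynthetic overview

1. Target ⇒ C4/C5 cis-diol (Mitsunobu inversion at C4 with angelic acid) ⇒ C4=C5 alkene (OsO4 anti to the C3 ester) ⇒ C3 ketone (reagent-controlled reduction, then (R)-2-methylbutanoate).
2. Seven-membered ring (formed last) ⇒ intramolecular vinylogous aldol of an enone dienolate onto a cyclobutanone, then radical removal of the bridgehead oxygen.
3. Cyclobutane and six-membered ring (formed together, first) ⇒ intramolecular vinylketene–alkene [2+2] of a 5,8-dioxygenated farnesoic-type acid chloride; the C5 silyloxy centre steers the face and later becomes the enone carbonyl.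
4. Acyclic acid ⇒ catalytic asymmetric vinylogous Mukaiyama aldol of a C10 enal (from ethyl 3-methyl-4-oxocrotonate and 3-methylbut-1-yne) with the silyl dienolate of methyl 3-methylbut-2-enoate.

Assumptions: the side-chain carbinol that later becomes the C3 ketone is carried as an epimer mixture (drawn without configuration) until it is oxidised; the (S,S) bisphosphoramide is taken to give Si-face addition and the (5S) alcohol, and because this centre is erased later the antipode is simply the one that makes the [2+2] give the ring enantiomer drawn; metal alkoxides that are only hydrolysed on work-up are not numbered; tricyclic compounds are numbered as tricyclo[5.4.0.0(2,8)]undecanes (C1 = CH next to the C11 carbonyl, C2 = CMe, C3–C5 = oxygenated carbons, C6 = CMe2, C7 and C8 = the other cyclobutane CH, C9–C11 = enone bridge).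

## Route

Step 1
Reactants: 1 ethyl (2E)-3-methyl-4-oxobut-2-enoate; 2 3-methylbut-1-yne
Product: 5 ethyl (2E,5E)-4-hydroxy-3,7-dimethylocta-2,5-dienoate (racemic), via alkenylzirconocene chloride 3 (not isolated), via alkenylmethylzinc 4 (not isolated)
Conditions: Cp2Zr(H)Cl, CH2Cl2, rt; Me2Zn, toluene, −65 °C; then 1, 0 °C; cold 0.5 M HCl
Reagents that add atoms: none
Why: Hydrozirconation gives the (E)-alkenylzirconocene, and after Zr-to-Zn transmetallation the alkenylzinc adds 1,2 to the aldehyde without touching the enoate (hydrozirconation–transmetallation alkenylation); the carbinol is left racemic because it is oxidised to a ketone in step 10.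

Step 2
Reactants: 5 ethyl (2E,5E)-4-hydroxy-3,7-dimethylocta-2,5-dienoate
Product: 6 ethyl (2E,5E)-3,7-dimethyl-4-(triethylsilyloxy)octa-2,5-dienoate
Conditions: Et3SiCl, imidazole, DMF, 0 °C → rt
Reagents that add atoms: chlorotriethylsilane CC[Si](Cl)(CC)CC
Why: Standard silylation; the triethylsilyl ether is chosen because it can later be removed oxidatively while a tert-butyldimethylsilyl ether stays.

Step 3
Reactants: 6 ethyl (2E,5E)-3,7-dimethyl-4-(triethylsilyloxy)octa-2,5-dienoate
Product: 7 (2E,5E)-3,7-dimethyl-4-(triethylsilyloxy)octa-2,5-dien-1-ol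
Conditions: iBu2AlH (2.2 equiv), CH2Cl2, −78 °C; aq. KNaC4H4O6
Reagents that add atoms: none
Why: 1,2-Reduction of the enoate by the aluminium hydride gives the allylic alcohol without conjugate reduction.

Step 4
Reactants: 7 (2E,5E)-3,7-dimethyl-4-(triethylsilyloxy)octa-2,5-dien-1-ol
Product: 8 (2E,5E)-3,7-dimethyl-4-(triethylsilyloxy)octa-2,5-dienal
Conditions: MnO2, CH2Cl2, rt
Reagents that add atoms: none
Why: Chemoselective allylic oxidation gives the (E)-enal without moving the trisubstituted double bond.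

Step 5
Reactants: 9 methyl 3-methylbut-2-enoate
Product: 10 tert-butyl[(1-methoxy-3-methylbuta-1,3-dien-1-yl)oxy]dimethylsilane
Conditions: LiN(iPr)2, THF, −78 °C; tBuMe2SiCl, DMPU, −78 °C → rt
Reagents that add atoms: tert-butyldimethylsilyl chloride CC(C)(C)[Si](C)(C)Cl
Why: γ-Deprotonation of the senecioate and O-silylation of the lithium dienolate give the silyl ketene acetal needed for the vinylogous Mukaiyama aldol.

Step 6
Reactants: 8 (2E,5E)-3,7-dimethyl-4-(triethylsilyloxy)octa-2,5-dienal; 10 tert-butyl[(1-methoxy-3-methylbuta-1,3-dien-1-yl)oxy]dimethylsilane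
Product: 11 methyl (2E,5S,6E,9E)-5-hydroxy-3,7,11-trimethyl-8-(triethylsilyloxy)dodeca-2,6,9-trienoate (C8 epimers)
Conditions: SiCl4 (1.1 equiv), (S,S)-bisphosphoramide 1,5-bis{methyl[(11bS)-3,5-dimethyl-4-oxido-3,5-dihydro-4H-dinaphtho[2,1-d:1',2'-f][1,3,2]diazaphosphepin-4-yl]amino}pentane (5 mol %), CH2Cl2, −78 °C; aq. KF/NaHCO3
Reagents that add atoms: none
Why: The phosphoramide-bound trichlorosilyl cation catalyses a γ-selective vinylogous Mukaiyama aldol addition in which the catalyst fixes the aldehyde face and so sets the (5S) carbinol, the only stereocentre the route has to create by catalyst control before the ring-forming step.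

Step 7
Reactants: 11 methyl (2E,5S,6E,9E)-5-hydroxy-3,7,11-trimethyl-8-(triethylsilyloxy)dodeca-2,6,9-trienoate
Product: 12 methyl (2E,5S,6E,9E)-5-(tert-butyldimethylsilyloxy)-3,7,11-trimethyl-8-(triethylsilyloxy)dodeca-2,6,9-trienoate
Conditions: tBuMe2SiOTf, 2,6-lutidine, CH2Cl2, −78 °C
Reagents that add atoms: tert-butyldimethylsilyl trifluoromethanesulfonate CC(C)(C)[Si](C)(C)OS(=O)(=O)C(F)(F)F
Why: Silylation of the secondary allylic alcohol with the silyl triflate installs the bulky group that controls the face in step 9 and survives to step 15.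

Step 8
Reactants: 12 methyl (2E,5S,6E,9E)-5-(tert-butyldimethylsilyloxy)-3,7,11-trimethyl-8-(triethylsilyloxy)dodeca-2,6,9-trienoate
Product: 13 (2E,5S,6E,9E)-5-(tert-butyldimethylsilyloxy)-3,7,11-trimethyl-8-(triethylsilyloxy)dodeca-2,6,9-trienoic acid
Conditions: KOSiMe3 (3 equiv), THF, rt; AcOH to pH 5
Reagents that add atoms: potassium trimethylsilanolate C[Si](C)(C)[O-].[K+]
Why: Anhydrous nucleophilic ester cleavage by the silanolate frees the acid without loss of either silyl ether and without vinylogous elimination of the δ-silyloxy group.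

Step 9
Reactants: 13 (2E,5S,6E,9E)-5-(tert-butyldimethylsilyloxy)-3,7,11-trimethyl-8-(triethylsilyloxy)dodeca-2,6,9-trienoic acid
Product: 16 (4S)-4-(tert-butyldimethylsilyloxy)-7-methyl-2-methylidene-7-[(2E)-4-methyl-1-(triethylsilyloxy)pent-2-en-1-yl]bicyclo[3.1.1]heptan-6-one (7-methyl syn to the C2–C4 bridge; 4-silyloxy on the C6 side; side-chain epimers), via acid chloride 14 (not isolated), via vinylketene 15 (not isolated)
Conditions: 1-chloro-N,N,2-trimethylprop-1-en-1-amine, CH2Cl2, 0 °C → rt; then slow addition to Et3N (3 equiv) in toluene (0.005 M), 110 °C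
Reagents that add atoms: none
Why: Thermal intramolecular vinylketene–alkene [2+2] cycloaddition (the type used for bergamotene and β-pinene) builds the cyclobutanone and the six-membered ring at once: the ketene carbonyl carbon bonds to the less substituted alkene carbon and the ketene α-carbon to the cation-stabilising disubstituted one (bridged, not fused), suprafacial addition to the (6E)-alkene puts the methyl syn and the side chain anti to the C2–C4 bridge, and the (5S)-silyloxy group sits pseudo-axial away from the forming quaternary carbon (A(1,3) strain with the cis methyl) and so selects the alkene face; an exocyclic/endocyclic alkene isomer mixture converges in step 16.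

Step 10
Reactants: 16 (4S)-4-(tert-butyldimethylsilyloxy)-7-methyl-2-methylidene-7-[(2E)-4-methyl-1-(triethylsilyloxy)pent-2-en-1-yl]bicyclo[3.1.1]heptan-6-one
Product: 18 (4S)-4-(tert-butyldimethylsilyloxy)-7-methyl-2-methylidene-7-[(2E)-4-methylpent-2-enoyl]bicyclo[3.1.1]heptan-6-one, via allylic alcohol 17 (not isolated)
Conditions: IBX (2-iodoxybenzoic acid, 3 equiv), DMSO, rt → 40 °C
Reagents that add atoms: none
Why: IBX in DMSO cleaves the triethylsilyl ether selectively and oxidises the freed allylic alcohol in the same flask (oxidative desilylation), which converges both side-chain epimers to one enone.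

Step 11
Reactants: 18 (4S)-4-(tert-butyldimethylsilyloxy)-7-methyl-2-methylidene-7-[(2E)-4-methylpent-2-enoyl]bicyclo[3.1.1]heptan-6-one
Product: 22 O-[(11S)-11-(tert-butyldimethylsilyloxy)-2,6,6-trimethyl-9-methylidene-3-oxotricyclo[5.4.0.0(2,8)]undec-4-en-7-yl] S-methyl carbonodithioate, via potassium dienolate 19 (not isolated), via potassium alkoxide 20 (not isolated), via potassium xanthate 21 (not isolated)
Conditions: KN(SiMe3)2 (1.2 equiv), THF, −78 → −30 °C; CS2, −78 °C; MeI, −78 °C → rt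
Reagents that add atoms: carbon disulfide S=C=S; iodomethane CI
Why: Proposed new method: the only acidic C–H is the γ-methine of the enone (the cyclobutanone is flanked by bridgeheads and the enone carbonyl by a quaternary carbon), so the potassium dienolate forms there and its γ-carbon, held under the anti face of the cyclobutanone by the 1,3-diaxial arrangement, adds to the strained carbonyl (intramolecular vinylogous aldol; α-attack would give a far more strained bicyclo[2.1.1]hexane and is reversible), which closes the seven-membered ring with the new C–C bond necessarily anti, and the alkoxide is trapped as its xanthate before retro-aldol can occur (closest known types: intramolecular vinylogous aldol cyclisation and alkoxide/CS2/MeI xanthate formation).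

Step 12
Reactants: 22 O-[(11S)-11-(tert-butyldimethylsilyloxy)-2,6,6-trimethyl-9-methylidene-3-oxotricyclo[5.4.0.0(2,8)]undec-4-en-7-yl] S-methyl carbonodithioate
Product: 23 O-[(11S)-11-(tert-butyldimethylsilyloxy)-3-hydroxy-2,6,6-trimethyl-9-methylidenetricyclo[5.4.0.0(2,8)]undec-4-en-7-yl] S-methyl carbonodithioate (3-OH on the C1 side)
Conditions: (S)-1-methyl-3,3-diphenyltetrahydro-1H,3H-pyrrolo[1,2-c][1,3,2]oxazaborole (0.3 equiv), catecholborane (2 equiv), toluene, −78 °C; aq. NaOH
Reagents that add atoms: none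
Why: Corey–Bakshi–Shibata reduction under reagent control, needed because the two faces of this ketone are almost equivalent in the near-symmetric cage: with quaternary C2 as the large and the cis-alkenyl carbon as the small substituent the (S)-catalyst delivers hydride from the C8 side and places the hydroxyl on the C1 side (the antipodal catalyst is used if the large/small roles prove reversed).

Step 13
Reactants: 23 O-[(11S)-11-(tert-butyldimethylsilyloxy)-3-hydroxy-2,6,6-trimethyl-9-methylidenetricyclo[5.4.0.0(2,8)]undec-4-en-7-yl] S-methyl carbonodithioate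
Product: 24 (11S)-11-(tert-butyldimethylsilyloxy)-2,6,6-trimethyl-9-methylidenetricyclo[5.4.0.0(2,8)]undec-4-en-3-ol (3-OH on the C1 side)
Conditions: Bu3SnH (4 equiv), PhSeSePh (10 mol %), 2,2'-azobis(2-methylpropionitrile) (20 mol %), toluene, 100 °C
Reagents that add atoms: none
Why: Barton–McCombie deoxygenation: the tertiary xanthate cannot undergo Chugaev elimination (only bridgehead β-hydrogens), the bridgehead cyclobutyl radical can take hydrogen only on its single exposed lobe so C7–H has the cage-imposed configuration, and PhSeH formed in situ traps the radical faster than a 1,2-vinyl shift.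

Step 14
Reactants: 24 (11S)-11-(tert-butyldimethylsilyloxy)-2,6,6-trimethyl-9-methylidenetricyclo[5.4.0.0(2,8)]undec-4-en-3-ol; 25 (2R)-2-methylbutanoic acid
Product: 26 (11S)-11-(tert-butyldimethylsilyloxy)-2,6,6-trimethyl-9-methylidenetricyclo[5.4.0.0(2,8)]undec-4-en-3-yl (2R)-2-methylbutanoate
Conditions: N,N'-dicyclohexylcarbodiimide, 4-(dimethylamino)pyridine (0.3 equiv), CH2Cl2, 0 °C → rt
Reagents that add atoms: none
Why: Steglich esterification of the only free hydroxyl introduces the (2R)-2-methylbutanoate at C3 before any other hydroxyl exists.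

Step 15
Reactants: 26 (11S)-11-(tert-butyldimethylsilyloxy)-2,6,6-trimethyl-9-methylidenetricyclo[5.4.0.0(2,8)]undec-4-en-3-yl (2R)-2-methylbutanoate
Product: 27 (11S)-11-hydroxy-2,6,6-trimethyl-9-methylidenetricyclo[5.4.0.0(2,8)]undec-4-en-3-yl (2R)-2-methylbutanoate
Conditions: Bu4NF, AcOH (1:1), THF, rt → 40 °C
Reagents that add atoms: none
Why: Fluoride cleaves the secondary silyl ether, and the acetic acid buffer keeps the ester and the acid-sensitive pinene-like skeleton intact.

Step 16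
Reactants: 27 (11S)-11-hydroxy-2,6,6-trimethyl-9-methylidenetricyclo[5.4.0.0(2,8)]undec-4-en-3-yl (2R)-2-methylbutanoate
Product: 29 2,6,6,9-tetramethyl-11-oxotricyclo[5.4.0.0(2,8)]undeca-4,9-dien-3-yl (2R)-2-methylbutanoate, via deconjugated ketone 28 (not isolated)
Conditions: Dess–Martin periodinane, NaHCO3, CH2Cl2, 0 °C → rt; then 1,8-diazabicyclo[5.4.0]undec-7-ene (0.5 equiv), rt
Reagents that add atoms: none
Why: Dess–Martin oxidation gives the β,γ-unsaturated ketone and the amidine base moves the exocyclic double bond into conjugation through the dienol (only C10 can enolise, C1 is a bridgehead), which gives the verbenone-type enone and erases the controlling C11 stereocentre.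

Step 17
Reactants: 29 2,6,6,9-tetramethyl-11-oxotricyclo[5.4.0.0(2,8)]undeca-4,9-dien-3-yl (2R)-2-methylbutanoate
Product: 30 4,5-dihydroxy-2,6,6,9-tetramethyl-11-oxotricyclo[5.4.0.0(2,8)]undec-9-en-3-yl (2R)-2-methylbutanoate (3-O on the C1 side; 4-OH and 5-OH on the C8 side)
Conditions: OsO4 (10 mol %), N-methylmorpholine N-oxide (2 equiv), acetone/H2O 5:1, rt
Reagents that add atoms: osmium tetroxide O=[Os](=O)(=O)=O; N-methylmorpholine N-oxide C[N+]1([O-])CCOCC1; water O
Why: Upjohn dihydroxylation: the conjugated trisubstituted C9=C10 bond is electron-poor and inert, and OsO4 adds to C4=C5 from the face opposite the allylic C3 ester (steric and Kishi anti selectivity), giving the cis-diol on the C8 side.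

Step 18
Reactants: 30 4,5-dihydroxy-2,6,6,9-tetramethyl-11-oxotricyclo[5.4.0.0(2,8)]undec-9-en-3-yl (2R)-2-methylbutanoate; 31 (2Z)-2-methylbut-2-enoic acid (angelic acid)
Product: 33 5-hydroxy-2,6,6,9-tetramethyl-3-[(2R)-2-methylbutanoyloxy]-11-oxotricyclo[5.4.0.0(2,8)]undec-9-en-4-yl (2Z)-2-methylbut-2-enoate (CNP0202800.1), via alkoxyphosphonium angelate 32 (not isolated)
Conditions: PPh3 (2 equiv), diisopropyl azodicarboxylate (2 equiv), toluene, 0 °C → rt
Reagents that add atoms: none
Why: Mitsunobu esterification: angelate displaces the oxyphosphonium group at C4 with inversion (SN2 at C5 is blocked by the adjacent quaternary carbon), which puts the angelate cis to the C3 ester and trans to the free C5 hydroxyl without exposing the (Z)-ester to acid, base or heat.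

## Compound list

1 | ethyl (2E)-3-methyl-4-oxobut-2-enoate | CCOC(=O)/C=C(\C)C=O | starting material
2 | 3-methylbut-1-yne | CC(C)C#C | starting material
3 | chlorobis(cyclopentadienyl)[(1E)-3-methylbut-1-en-1-yl]zirconium (not isolated) | CC(C)/C=C/[Zr](Cl)(C1C=CC=C1)C1C=CC=C1 | intermediate
4 | methyl[(1E)-3-methylbut-1-en-1-yl]zinc (not isolated) | CC(C)/C=C/[Zn]C | intermediate
5 | ethyl (2E,5E)-4-hydroxy-3,7-dimethylocta-2,5-dienoate, racemic | CCOC(=O)/C=C(\C)C(O)/C=C/C(C)C | intermediate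
6 | ethyl (2E,5E)-3,7-dimethyl-4-(triethylsilyloxy)octa-2,5-dienoate, racemic | CCOC(=O)/C=C(\C)C(O[Si](CC)(CC)CC)/C=C/C(C)C | intermediate
7 | (2E,5E)-3,7-dimethyl-4-(triethylsilyloxy)octa-2,5-dien-1-ol, racemic | OC/C=C(\C)C(O[Si](CC)(CC)CC)/C=C/C(C)C | intermediate
8 | (2E,5E)-3,7-dimethyl-4-(triethylsilyloxy)octa-2,5-dienal, racemic | O=C/C=C(\C)C(O[Si](CC)(CC)CC)/C=C/C(C)C | intermediate
9 | methyl 3-methylbut-2-enoate | COC(=O)C=C(C)C | starting material
10 | tert-butyl[(1-methoxy-3-methylbuta-1,3-dien-1-yl)oxy]dimethylsilane | COC(=CC(C)=C)O[Si](C)(C)C(C)(C)C | intermediate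
11 | methyl (2E,5S,6E,9E)-5-hydroxy-3,7,11-trimethyl-8-(triethylsilyloxy)dodeca-2,6,9-trienoate, C8 epimers | COC(=O)/C=C(\C)C[C@H](O)/C=C(\C)C(O[Si](CC)(CC)CC)/C=C/C(C)C | intermediate
12 | methyl (2E,5S,6E,9E)-5-(tert-butyldimethylsilyloxy)-3,7,11-trimethyl-8-(triethylsilyloxy)dodeca-2,6,9-trienoate, C8 epimers | COC(=O)/C=C(\C)C[C@H](O[Si](C)(C)C(C)(C)C)/C=C(\C)C(O[Si](CC)(CC)CC)/C=C/C(C)C | intermediate
13 | (2E,5S,6E,9E)-5-(tert-butyldimethylsilyloxy)-3,7,11-trimethyl-8-(triethylsilyloxy)dodeca-2,6,9-trienoic acid, C8 epimers | OC(=O)/C=C(\C)C[C@H](O[Si](C)(C)C(C)(C)C)/C=C(\C)C(O[Si](CC)(CC)CC)/C=C/C(C)C | intermediate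
14 | acid chloride of 13 (not isolated) | ClC(=O)/C=C(\C)C[C@H](O[Si](C)(C)C(C)(C)C)/C=C(\C)C(O[Si](CC)(CC)CC)/C=C/C(C)C | intermediate
15 | (5S,6E,9E)-5-(tert-butyldimethylsilyloxy)-7,11-dimethyl-3-methylidene-8-(triethylsilyloxy)dodeca-1,6,9-trien-1-one, vinylketene (not isolated) | O=C=CC(=C)C[C@H](O[Si](C)(C)C(C)(C)C)/C=C(\C)C(O[Si](CC)(CC)CC)/C=C/C(C)C | intermediate
16 | (4S)-4-(tert-butyldimethylsilyloxy)-7-methyl-2-methylidene-7-[(2E)-4-methyl-1-(triethylsilyloxy)pent-2-en-1-yl]bicyclo[3.1.1]heptan-6-one; 7-methyl syn to C2–C4, 4-O on the C6 side, side-chain epimers | O=C1[C@H]2[C@@H](O[Si](C)(C)C(C)(C)C)CC(=C)[C@@H]1[C@@]2(C)C(O[Si](CC)(CC)CC)/C=C/C(C)C | intermediate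
17 | (4S)-4-(tert-butyldimethylsilyloxy)-7-[(2E)-1-hydroxy-4-methylpent-2-en-1-yl]-7-methyl-2-methylidenebicyclo[3.1.1]heptan-6-one (not isolated) | O=C1[C@H]2[C@@H](O[Si](C)(C)C(C)(C)C)CC(=C)[C@@H]1[C@@]2(C)C(O)/C=C/C(C)C | intermediate
18 | (4S)-4-(tert-butyldimethylsilyloxy)-7-methyl-2-methylidene-7-[(2E)-4-methylpent-2-enoyl]bicyclo[3.1.1]heptan-6-one | O=C1[C@H]2[C@@H](O[Si](C)(C)C(C)(C)C)CC(=C)[C@@H]1[C@@]2(C)C(=O)/C=C/C(C)C | intermediate
19 | potassium dienolate of 18 (not isolated) | O=C1[C@H]2[C@@H](O[Si](C)(C)C(C)(C)C)CC(=C)[C@@H]1[C@@]2(C)C([O-])=CC=C(C)C.[K+] | intermediate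
20 | potassium (11S)-11-(tert-butyldimethylsilyloxy)-2,6,6-trimethyl-9-methylidene-3-oxotricyclo[5.4.0.0(2,8)]undec-4-en-7-olate (not isolated) | C1=CC(C)(C)[C@]2([O-])[C@H]3[C@@H](O[Si](C)(C)C(C)(C)C)CC(=C)[C@@H]2[C@@]3(C)C1=O.[K+] | intermediate
21 | potassium O-alkyl carbonodithioate of 20 (not isolated) | C1=CC(C)(C)[C@]2(OC(=S)[S-])[C@H]3[C@@H](O[Si](C)(C)C(C)(C)C)CC(=C)[C@@H]2[C@@]3(C)C1=O.[K+] | intermediate
22 | O-[(11S)-11-(tert-butyldimethylsilyloxy)-2,6,6-trimethyl-9-methylidene-3-oxotricyclo[5.4.0.0(2,8)]undec-4-en-7-yl] S-methyl carbonodithioate; 7-O on the side of the C9–C11 bridge | C1=CC(C)(C)[C@]2(OC(=S)SC)[C@H]3[C@@H](O[Si](C)(C)C(C)(C)C)CC(=C)[C@@H]2[C@@]3(C)C1=O | intermediate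
23 | O-[(11S)-11-(tert-butyldimethylsilyloxy)-3-hydroxy-2,6,6-trimethyl-9-methylidenetricyclo[5.4.0.0(2,8)]undec-4-en-7-yl] S-methyl carbonodithioate; 3-OH on the C1 side | C1=CC(C)(C)[C@]2(OC(=S)SC)[C@H]3[C@@H](O[Si](C)(C)C(C)(C)C)CC(=C)[C@@H]2[C@@]3(C)[C@@H]1O | intermediate
24 | (11S)-11-(tert-butyldimethylsilyloxy)-2,6,6-trimethyl-9-methylidenetricyclo[5.4.0.0(2,8)]undec-4-en-3-ol; 3-OH on the C1 side | C1=CC(C)(C)[C@@H]2[C@H]3[C@@H](O[Si](C)(C)C(C)(C)C)CC(=C)[C@@H]2[C@@]3(C)[C@@H]1O | intermediate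
25 | (2R)-2-methylbutanoic acid | CC[C@@H](C)C(=O)O | starting material
26 | (11S)-11-(tert-butyldimethylsilyloxy)-2,6,6-trimethyl-9-methylidenetricyclo[5.4.0.0(2,8)]undec-4-en-3-yl (2R)-2-methylbutanoate | C1=CC(C)(C)[C@@H]2[C@H]3[C@@H](O[Si](C)(C)C(C)(C)C)CC(=C)[C@@H]2[C@@]3(C)[C@@H]1OC(=O)[C@H](C)CC | intermediate
27 | (11S)-11-hydroxy-2,6,6-trimethyl-9-methylidenetricyclo[5.4.0.0(2,8)]undec-4-en-3-yl (2R)-2-methylbutanoate | C1=CC(C)(C)[C@@H]2[C@H]3[C@@H](O)CC(=C)[C@@H]2[C@@]3(C)[C@@H]1OC(=O)[C@H](C)CC | intermediate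
28 | 2,6,6-trimethyl-9-methylidene-11-oxotricyclo[5.4.0.0(2,8)]undec-4-en-3-yl (2R)-2-methylbutanoate (not isolated) | C1=CC(C)(C)[C@@H]2[C@H]3C(=O)CC(=C)[C@@H]2[C@@]3(C)[C@@H]1OC(=O)[C@H](C)CC | intermediate
29 | 2,6,6,9-tetramethyl-11-oxotricyclo[5.4.0.0(2,8)]undeca-4,9-dien-3-yl (2R)-2-methylbutanoate | C1=CC(C)(C)[C@@H]2[C@H]3C(=O)C=C(C)[C@@H]2[C@@]3(C)[C@@H]1OC(=O)[C@H](C)CC | intermediate
30 | 4,5-dihydroxy-2,6,6,9-tetramethyl-11-oxotricyclo[5.4.0.0(2,8)]undec-9-en-3-yl (2R)-2-methylbutanoate; 3-O on the C1 side, 4-OH and 5-OH on the C8 side | O[C@H]1[C@@H](O)C(C)(C)[C@@H]2[C@H]3C(=O)C=C(C)[C@@H]2[C@@]3(C)[C@@H]1OC(=O)[C@H](C)CC | intermediate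
31 | (2Z)-2-methylbut-2-enoic acid (angelic acid) | C/C=C(/C)C(=O)O | starting material
32 | C4-O-triphenylphosphonium derivative of 30 as its angelate salt (not isolated) | C/C=C(/C)C(=O)[O-].c1ccccc1[P+](c1ccccc1)(c1ccccc1)O[C@H]1[C@@H](O)C(C)(C)[C@@H]2[C@H]3C(=O)C=C(C)[C@@H]2[C@@]3(C)[C@@H]1OC(=O)[C@H](C)CC | intermediate
33 | 5-hydroxy-2,6,6,9-tetramethyl-3-[(2R)-2-methylbutanoyloxy]-11-oxotricyclo[5.4.0.0(2,8)]undec-9-en-4-yl (2Z)-2-methylbut-2-enoate; 3-O and 4-O on the C1 side, 5-OH on the C8 side (CNP0202800.1) | C/C=C(/C)C(=O)O[C@@H]1[C@@H](O)C(C)(C)[C@@H]2[C@H]3C(=O)C=C(C)[C@@H]2[C@@]3(C)[C@@H]1OC(=O)[C@H](C)CC | target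

## Count and risks

Total step count: 18. Longest linear sequence: 17 steps (steps 1–4 and 6–18; step 5 makes the dienolate used in step 6).

The three steps most likely to fail:

**Step 9 (vinylketene [2+2]).** The alkene is flanked by two allylic silyloxy groups and is less nucleophilic than in the parent farnesoic case, so ketene oligomerisation may compete, and the face selectivity rests on a conformational argument. A minor face isomer is a diastereomer as long as the C4 silyl ether is present and can be removed by chromatography. Fallback, setting out from 12 and coming back at 16, switches to the more electrophilic keteniminium [2+2]. Kinetic deconjugation of 12 (LiN(iPr)2, THF/DMPU, −78 °C; AcOH quench) gives methyl (5S,6E,9E)-5-(tert-butyldimethylsilyloxy)-7,11-dimethyl-3-methylidene-8-(triethylsilyloxy)dodeca-6,9-dienoate F1. KOSiMe3 converts it into the corresponding acid F2, and coupling with pyrrolidine (1-ethyl-3-(3-dimethylaminopropyl)carbodiimide) gives the pyrrolidine amide F3. Tf2O and 2,4,6-collidine in 1,2-dichloroethane (0 → 80 °C) turn F3 into the vinylketeniminium triflate F4, which closes with the same polarity-controlled regiochemistry to the cyclobutaniminium triflate F5. Aqueous NaHCO3 hydrolysis of F5 gives ketone 16.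

**Step 11 (vinylogous aldol ring closure with xanthate trapping).** γ-Deprotonation of a tertiary C–H, γ- versus α-attack and a possible retro-aldol equilibrium are all untested on this cage. Fallback, setting out from 18 and coming back at 22, uses a Lewis-acid vinylogous Mukaiyama aldol, which is γ-selective and made irreversible by silyl transfer. Me3SiOTf/Et3N (CH2Cl2, 0 °C) gives the silyloxydiene (4S)-4-(tert-butyldimethylsilyloxy)-7-methyl-2-methylidene-7-[4-methyl-1-(trimethylsilyloxy)penta-1,3-dien-1-yl]bicyclo[3.1.1]heptan-6-one F6. BF3·OEt2 with 2,6-di-tert-butylpyridine (CH2Cl2, −78 °C) closes the ring to (11S)-11-(tert-butyldimethylsilyloxy)-2,6,6-trimethyl-9-methylidene-7-(trimethylsilyloxy)tricyclo[5.4.0.0(2,8)]undec-4-en-3-one F7. Citric acid in MeOH (0 °C) frees the tertiary alcohol (11S)-11-(tert-butyldimethylsilyloxy)-7-hydroxy-2,6,6-trimethyl-9-methylidenetricyclo[5.4.0.0(2,8)]undec-4-en-3-one F8, and NaH, CS2, then MeI (THF, −40 °C) converts F8 into xanthate 22.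

**Step 18 (Mitsunobu inversion at C4).** The C4 hydroxyl is hindered, and the trans C3 ester could participate (acyloxonium) and scramble the acyl groups or give retention. Fallback, setting out from 30 and coming back at 33, uses a sulfonate displacement by a free carboxylate. Tf2O/pyridine (CH2Cl2, −40 °C) triflates only the C4 hydroxyl to give 5-hydroxy-2,6,6,9-tetramethyl-11-oxo-4-(trifluoromethylsulfonyloxy)tricyclo[5.4.0.0(2,8)]undec-9-en-3-yl (2R)-2-methylbutanoate F9. Cesium (2Z)-2-methylbut-2-enoate F10 (from 31 and Cs2CO3) with 18-crown-6 in toluene at rt displaces the triflate with inversion, the same carboxylate-on-triflate inversion used next to trans esters in carbohydrates, and gives 33.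

Further compounds
F1 | step 9 | methyl (5S,6E,9E)-5-(tert-butyldimethylsilyloxy)-7,11-dimethyl-3-methylidene-8-(triethylsilyloxy)dodeca-6,9-dienoate | COC(=O)CC(=C)C[C@H](O[Si](C)(C)C(C)(C)C)/C=C(\C)C(O[Si](CC)(CC)CC)/C=C/C(C)C
F2 | step 9 | (5S,6E,9E)-5-(tert-butyldimethylsilyloxy)-7,11-dimethyl-3-methylidene-8-(triethylsilyloxy)dodeca-6,9-dienoic acid | OC(=O)CC(=C)C[C@H](O[Si](C)(C)C(C)(C)C)/C=C(\C)C(O[Si](CC)(CC)CC)/C=C/C(C)C
F3 | step 9 | 1-[(5S,6E,9E)-5-(tert-butyldimethylsilyloxy)-7,11-dimethyl-3-methylidene-8-(triethylsilyloxy)dodeca-6,9-dienoyl]pyrrolidine | O=C(CC(=C)C[C@H](O[Si](C)(C)C(C)(C)C)/C=C(\C)C(O[Si](CC)(CC)CC)/C=C/C(C)C)N1CCCC1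
F4 | step 9 | vinylketeniminium triflate from F3 (not isolated) | C(=C=[N+]1CCCC1)C(=C)C[C@H](O[Si](C)(C)C(C)(C)C)/C=C(\C)C(O[Si](CC)(CC)CC)/C=C/C(C)C.[O-]S(=O)(=O)C(F)(F)F
F5 | step 9 | 1-[(4S)-4-(tert-butyldimethylsilyloxy)-7-methyl-2-methylidene-7-[(2E)-4-methyl-1-(triethylsilyloxy)pent-2-en-1-yl]bicyclo[3.1.1]heptan-6-ylidene]pyrrolidinium triflate (not isolated) | [N+]1(CCCC1)=C2[C@H]3[C@@H](O[Si](C)(C)C(C)(C)C)CC(=C)[C@@H]2[C@@]3(C)C(O[Si](CC)(CC)CC)/C=C/C(C)C.[O-]S(=O)(=O)C(F)(F)F
F6 | step 11 | (4S)-4-(tert-butyldimethylsilyloxy)-7-methyl-2-methylidene-7-[4-methyl-1-(trimethylsilyloxy)penta-1,3-dien-1-yl]bicyclo[3.1.1]heptan-6-one | O=C1[C@H]2[C@@H](O[Si](C)(C)C(C)(C)C)CC(=C)[C@@H]1[C@@]2(C)C(O[Si](C)(C)C)=CC=C(C)C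
F7 | step 11 | (11S)-11-(tert-butyldimethylsilyloxy)-2,6,6-trimethyl-9-methylidene-7-(trimethylsilyloxy)tricyclo[5.4.0.0(2,8)]undec-4-en-3-one | C1=CC(C)(C)[C@]2(O[Si](C)(C)C)[C@H]3[C@@H](O[Si](C)(C)C(C)(C)C)CC(=C)[C@@H]2[C@@]3(C)C1=O
F8 | step 11 | (11S)-11-(tert-butyldimethylsilyloxy)-7-hydroxy-2,6,6-trimethyl-9-methylidenetricyclo[5.4.0.0(2,8)]undec-4-en-3-one | C1=CC(C)(C)[C@]2(O)[C@H]3[C@@H](O[Si](C)(C)C(C)(C)C)CC(=C)[C@@H]2[C@@]3(C)C1=O
F9 | step 18 | 5-hydroxy-2,6,6,9-tetramethyl-11-oxo-4-(trifluoromethylsulfonyloxy)tricyclo[5.4.0.0(2,8)]undec-9-en-3-yl (2R)-2-methylbutanoate (4-O on the C8 side) | O=S(=O)(O[C@H]1[C@@H](O)C(C)(C)[C@@H]2[C@H]3C(=O)C=C(C)[C@@H]2[C@@]3(C)[C@@H]1OC(=O)[C@H](C)CC)C(F)(F)F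
F10 | step 18 | cesium (2Z)-2-methylbut-2-enoate | C/C=C(/C)C(=O)[O-].[Cs+]
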